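**Retrosynthetic overview**
1. Structural feature: in the 1,2-dioxane ring (O–O, C3, C4, C5, C6; chain numbered from the acid carbon C1), the C2-bearing side chain on C3 and the methyl on C6 lie on the same ring face. This cis-3,6 pattern results when O2 bonds through one face to both termini of a 3E,5Z C3=C4–C5=C6 diene.
2. Late disconnections: the C1 acid comes from a silyl-protected primary alcohol. The C11–C12 bond comes from a Wittig union of a β-cyclocitral-derived ylide with a C11 epoxy aldehyde, followed by diimide reduction. The C9–C10 oxirane comes from Sharpless epoxidation of the E-allylic alcohol made from a C11 ester.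
3. Central disconnection: the dioxane comes from diimide reduction of a 3,6-dihydro-1,2-dioxine, itself made by singlet-oxygen [4+2] on an acyclic triene ester. C3=C4 comes from a Julia–Kocienski coupling of a Roche-ester sulfone (C1–C3) with a nerol-derived Z-enal (C4–C9; C10/C11 are added by cross-metathesis with methyl methacrylate).
4. Ring order: the peroxide ring is formed first and the oxirane second. The purchased cyclohexene ring is attached last, because its tetrasubstituted alkene would not survive singlet oxygen.

Key step: step 10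

Remark: locants C1–C14 are those of the target chain and are used for all intermediates. CIP letters change only where substituent ranks change. Compound 23 is expected as an E/Z mixture at C11=C12, so its SMILES leaves that bond open. TBS = tert-butyldimethylsilyl; PT = 1-phenyl-1H-tetrazol-5-yl.

**Step 1**
Reactants: 1 nerol
Product: 2 neryl acetate
Conditions: Ac2O, Et3N, DMAP (cat.), CH2Cl2, 0 °C → rt
Reagents that add atoms: acetic anhydride CC(=O)OC(C)=O
Why: DMAP-catalysed O-acylation of a primary allylic alcohol leaves the Z-alkene untouched and turns it into a protected trisubstituted allylic alcohol that stays passive in the metathesis to come.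

**Step 2**
Reactants: 2 neryl acetate; 3 methyl methacrylate
Product: 4 methyl (2E,6Z)-8-acetoxy-2,6-dimethylocta-2,6-dienoate
Conditions: Hoveyda–Grubbs II (5 mol %), 3 (10 equiv), 1,4-benzoquinone (10 mol %), CH2Cl2, 40 °C
Reagents that add atoms: none
Why: Olefin cross-metathesis serves as a formal allylic oxidation of the prenyl terminus: the isopropylidene end is exchanged for the C(CH3)CO2Me end of 3 with loss of volatile isobutene, the trisubstituted enoate forms as its more stable E isomer, and the acetoxy-substituted C5=C6 alkene is a spectator olefin for this catalyst type, so its Z geometry is kept.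

**Step 3**
Reactants: 4 acetoxy dienoate
Product: 5 methyl (2E,6Z)-8-hydroxy-2,6-dimethylocta-2,6-dienoate
Conditions: K2CO3 (0.2 equiv), MeOH, 0 °C → rt
Reagents that add atoms: none
Why: Base-catalysed transesterification (Zemplén-type deacetylation) frees the C4 hydroxyl, exchange at the methyl ester being degenerate in methanol.

**Step 4**
Reactants: 5 hydroxy dienoate
Product: 6 methyl (2E,6Z)-2,6-dimethyl-8-oxoocta-2,6-dienoate (Z-enal ester, C4–C11)
Conditions: TEMPO (10 mol %), PhI(OAc)2, MeCN–pH 7 buffer, 0 °C
Reagents that add atoms: none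
Why: Oxoammonium (TEMPO/PhI(OAc)2) oxidation of an allylic alcohol stops at the aldehyde and is close to neutral, the condition under which neral-type Z-enals keep their geometry.

**Step 5**
Reactants: 7 methyl (S)-3-hydroxy-2-methylpropanoate (Roche ester)
Product: 8 methyl (S)-3-(tert-butyldimethylsilyloxy)-2-methylpropanoate
Conditions: TBSCl, imidazole, CH2Cl2, 0 °C → rt
Reagents that add atoms: tert-butyldimethylsilyl chloride CC(C)(C)[Si](C)(C)Cl
Why: Imidazole-promoted silylation of the primary alcohol does not involve the C2 stereocentre, which is bought with the Roche ester.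

**Step 6**
Reactants: 8 silyl ether ester
Product: 9 (R)-3-(tert-butyldimethylsilyloxy)-2-methylpropan-1-ol
Conditions: DIBAL-H (2.3 equiv), CH2Cl2, −78 → 0 °C; Rochelle salt
Reagents that add atoms: none
Why: Aluminium hydride reduction takes the ester straight to the primary alcohol, so no epimerisable aldehyde is handled and C2 is preserved (the descriptor becomes R by ranking only).

**Step 7**
Reactants: 9 monosilylated diol
Product: 10 5-{[(2S)-3-(tert-butyldimethylsilyloxy)-2-methylpropyl]sulfanyl}-1-phenyl-1H-tetrazole
Conditions: 1-phenyl-1H-tetrazole-5-thiol, PPh3, DIAD, THF, 0 °C → rt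
Reagents that add atoms: 1-phenyl-1H-tetrazole-5-thiol Sc1nnnn1-c1ccccc1
Why: Mitsunobu thioetherification occurs at the primary carbon C3 with the acidic tetrazole thiol, and the neighbouring stereocentre is not touched.

**Step 8**
Reactants: 10 PT sulfide
Product: 11 5-{[(2S)-3-(tert-butyldimethylsilyloxy)-2-methylpropyl]sulfonyl}-1-phenyl-1H-tetrazole
Conditions: (NH4)6Mo7O24·4H2O (10 mol %), 30 % aq. H2O2, EtOH, 0 °C → rt
Reagents that add atoms: hydrogen peroxide OO
Why: Molybdate-catalysed peroxide oxidation of sulfide to sulfone is the standard entry to Julia–Kocienski reagents and tolerates the primary TBS ether.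

**Step 9**
Reactants: 11 PT sulfone; 6 Z-enal ester
Product: 13 methyl (2E,6Z,8E,10R)-11-(tert-butyldimethylsilyloxy)-2,6,10-trimethylundeca-2,6,8-trienoate (chain locants 2R; 3E,5Z-diene; 9E-enoate), via potassio sulfone 12 (not isolated)
Conditions: KHMDS, THF, −78 °C; then 6, −78 °C → rt
Reagents that add atoms: none
Why: Julia–Kocienski olefination: the metallated PT sulfone adds to the aldehyde, Smiles rearrangement and loss of SO2 and tetrazololate form C3=C4, the pairing of an alkyl PT sulfone with a conjugated aldehyde and a potassium counter-ion favours the E alkene, and fast 1,2-addition at −78 °C leaves the 5Z alkene, the enoate and C2 unchanged.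

**Step 10**
Reactants: 13 triene ester
Product: 14 methyl (2E)-5-[(3R,6S)-6-[(2S)-1-(tert-butyldimethylsilyloxy)propan-2-yl]-3-methyl-3,6-dihydro-1,2-dioxin-3-yl]-2-methylpent-2-enoate (chain locants 2S,3S,6R; C3 side chain cis to C6 methyl)
Conditions: O2, tetraphenylporphyrin (1 mol %), CH2Cl2, −20 °C, visible light (white LED or sodium lamp)
Reagents that add atoms: dioxygen O=O
Why: Triplet-excited porphyrin passes its energy to O2, and the singlet oxygen adds suprafacially to C3 and C6 of the s-cis rotamer of the 3E,5Z-diene in a concerted, asynchronous [π4s+π2s] cycloaddition, the known photooxygenation of acyclic 1,3-dienes to 3,6-dihydro-1,2-dioxines. The ring O–O–C3–C4=C5–C6 closes in this single event as a six-membered [4+2] closure, both C–O bonds being made on one diene face and the new C4=C5 alkene being held cis by the ring. The C3/C6 relationship comes from the diene geometry: the two outward groups (C2 on C3, the methyl on C6) finish cis and the inward C7 chain trans to them, which is the relative configuration of the target. The absolute sense comes from C2: with C2–H eclipsing C3=C4 to minimise allylic strain, CH2OTBS screens one face and O2 should enter from the methyl-bearing face to give 3S,6R, a bias expected to be moderate, so the facial isomer is removed by chromatography. Chemoselectivity is needed against Schenck ene reactions: C9=C10 is deactivated by its ester, the oxidation-prone cyclohexene is not yet present, and an aprotic, weakly polar solvent at low temperature holds back both the ene path at C6–CH3/C7–H2 and any stepwise zwitterionic leakage that would scramble C6. The low triplet energy of the porphyrin cannot sensitise E/Z isomerisation of the diene.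

**Step 11**
Reactants: 14 dihydrodioxine
Product: 15 methyl (2E)-5-[(3R,6S)-6-[(2S)-1-(tert-butyldimethylsilyloxy)propan-2-yl]-3-methyl-1,2-dioxan-3-yl]-2-methylpent-2-enoate
Conditions: KO2CN=NCO2K (portionwise), AcOH, MeOH–CH2Cl2, 0 °C → rt, monitored
Reagents that add atoms: none
Why: Diimide reduction (concerted syn transfer of H2) saturates the cis-disubstituted C4=C5 ring alkene well before the trisubstituted conjugated C9=C10 alkene and does not touch the O–O bond, and it is done at once because the allylic peroxide with its C3–H would be at risk from hydride, titanium and ylide base later on.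

**Step 12**
Reactants: 15 dioxane enoate
Product: 16 (2E)-5-[(3R,6S)-6-[(2S)-1-(tert-butyldimethylsilyloxy)propan-2-yl]-3-methyl-1,2-dioxan-3-yl]-2-methylpent-2-en-1-ol
Conditions: DIBAL-H (2.5 equiv), CH2Cl2, −78 °C; Rochelle salt
Reagents that add atoms: none
Why: 1,2-Reduction of the enoate by DIBAL-H gives the E-allylic alcohol, a saturated dialkyl peroxide being expected to survive a short exposure to this reagent at −78 °C and the silyl ether being inert.

**Step 13**
Reactants: 16 allylic alcohol
Product: 17 [(2S,3S)-3-{2-[(3R,6S)-6-[(2S)-1-(tert-butyldimethylsilyloxy)propan-2-yl]-3-methyl-1,2-dioxan-3-yl]ethyl}-2-methyloxiran-2-yl]methanol (chain locants 2S,3S,6R,9S,10S)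
Conditions: Ti(OiPr)4 (15 mol %), L-(+)-DET (18 mol %), t-BuOOH (decane), 4 Å MS, CH2Cl2, −20 °C; aq. citric acid work-up (no Fe(II), sulfide or phosphite)
Reagents that add atoms: tert-butyl hydroperoxide CC(C)(C)OO
Why: Katsuki–Sharpless asymmetric epoxidation: the titanium/L-(+)-tartrate complex binds the allylic alcohol and delivers oxygen to the face that turns E-2-methylallylic alcohols into (2S,3S)-epoxy alcohols, which sets 9S,10S under reagent control with the remote ring centres having no say, and the trans relation of C8 and C11 follows from the E alkene.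

**Step 14**
Reactants: 17 epoxy alcohol
Product: 18 (2R,3S)-3-{2-[(3R,6S)-6-[(2S)-1-(tert-butyldimethylsilyloxy)propan-2-yl]-3-methyl-1,2-dioxan-3-yl]ethyl}-2-methyloxirane-2-carbaldehyde
Conditions: TEMPO (10 mol %), PhI(OAc)2, CH2Cl2, 0 °C → rt
Reagents that add atoms: none
Why: Oxoammonium oxidation of the primary epoxy alcohol stops at the aldehyde under anhydrous conditions, and C10 is quaternary and cannot epimerise (its descriptor becomes R by ranking only).

**Step 15**
Reactants: 19 β-cyclocitral
Product: 20 β-cyclogeraniol, (2,6,6-trimethylcyclohex-1-en-1-yl)methanol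
Conditions: NaBH4, MeOH, 0 °C
Reagents that add atoms: none
Why: Borohydride 1,2-reduction of the hindered enal gives the allylic alcohol without touching the tetrasubstituted alkene.

**Step 16**
Reactants: 20 β-cyclogeraniol
Product: 21 [(2,6,6-trimethylcyclohex-1-en-1-yl)methyl]triphenylphosphonium bromide
Conditions: Ph3P·HBr, MeOH, rt
Reagents that add atoms: triphenylphosphine hydrobromide [Br-].c1ccc(cc1)[PH+](c1ccccc1)c1ccccc1
Why: Acid-mediated phosphonium salt formation from an allylic alcohol: HBr ionises the allylic C–O bond and PPh3 captures the cation at its unhindered primary terminus.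

**Step 17**
Reactants: 21 phosphonium bromide; 18 epoxy aldehyde
Product: 23 11,12-didehydro derivative of 24 (C11=C12–C13=C14 diene; E/Z at C11=C12; 2S,3S,6R,9S,10S), via cyclogeranyl ylide 22 (not isolated)
Conditions: NaHMDS, THF, −78 → 0 °C; then 18, −78 °C → rt
Reagents that add atoms: none
Why: Wittig olefination: the semi-stabilised allylic ylide should add to the non-enolisable aldehyde much faster than it can act as a base on C3–H of the saturated dioxane, and the E/Z ratio at C11=C12 is irrelevant because this alkene is reduced next.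

**Step 18**
Reactants: 23 Wittig diene
Product: 24 tert-butyl(dimethyl){(2S)-2-[(3S,6R)-6-methyl-6-(2-{(2S,3S)-3-methyl-3-[2-(2,6,6-trimethylcyclohex-1-en-1-yl)ethyl]oxiran-2-yl}ethyl)-1,2-dioxan-3-yl]propoxy}silane
Conditions: 2-nitrobenzenesulfonohydrazide (portionwise), Et3N, CH2Cl2, rt
Reagents that add atoms: none
Why: Diimide reduction: only the disubstituted C11=C12 alkene accepts H2, the tetrasubstituted ring alkene being inert to diimide, and the amine-buffered, metal-free conditions spare the O–O bond and the allylic oxirane.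

**Step 19**
Reactants: 24 silyl ether
Product: 25 (2S)-2-[(3S,6R)-6-methyl-6-(2-{(2S,3S)-3-methyl-3-[2-(2,6,6-trimethylcyclohex-1-en-1-yl)ethyl]oxiran-2-yl}ethyl)-1,2-dioxan-3-yl]propan-1-ol
Conditions: TBAF, AcOH (1:1), THF, 0 °C → rt
Reagents that add atoms: none
Why: Fluoride-induced cleavage of the Si–O bond is buffered with acetic acid so that neither base-induced Kornblum–DeLaMare fragmentation at C3–H nor acid opening of the oxirane sets in.

**Step 20**
Reactants: 25 primary alcohol
Product: 27 (2R)-2-[(3S,6R)-6-methyl-6-(2-{(2S,3S)-3-methyl-3-[2-(2,6,6-trimethylcyclohex-1-en-1-yl)ethyl]oxiran-2-yl}ethyl)-1,2-dioxan-3-yl]propanoic acid (CNP0204283.1), via aldehyde 26 (not isolated)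
Conditions: TEMPO (20 mol %), PhI(OAc)2 (2.5 equiv), MeCN–pH 7 buffer, 0 °C → rt
Reagents that add atoms: water O
Why: TEMPO/PhI(OAc)2 oxidation in aqueous medium runs alcohol → aldehyde → hydrate → acid in one flask near neutrality, so C2 is not epimerised, the β-peroxy aldehyde has no time to eliminate, and the alkene, oxirane and O–O bond persist.

**Compound list**
1 | nerol, (2Z)-3,7-dimethylocta-2,6-dien-1-ol | CC(C)=CCC/C(C)=C\CO | starting material
2 | neryl acetate | CC(C)=CCC/C(C)=C\COC(C)=O | intermediate
3 | methyl methacrylate | C=C(C)C(=O)OC | starting material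
4 | methyl (2E,6Z)-8-acetoxy-2,6-dimethylocta-2,6-dienoate | COC(=O)/C(C)=C/CC/C(C)=C\COC(C)=O | intermediate
5 | methyl (2E,6Z)-8-hydroxy-2,6-dimethylocta-2,6-dienoate | COC(=O)/C(C)=C/CC/C(C)=C\CO | intermediate
6 | methyl (2E,6Z)-2,6-dimethyl-8-oxoocta-2,6-dienoate | COC(=O)/C(C)=C/CC/C(C)=C\C=O | intermediate
7 | methyl (S)-3-hydroxy-2-methylpropanoate | COC(=O)[C@@H](C)CO | starting material
8 | methyl (S)-3-(tert-butyldimethylsilyloxy)-2-methylpropanoate | COC(=O)[C@@H](C)CO[Si](C)(C)C(C)(C)C | intermediate
9 | (R)-3-(tert-butyldimethylsilyloxy)-2-methylpropan-1-ol | OC[C@@H](C)CO[Si](C)(C)C(C)(C)C | intermediate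
10 | (S)-PT sulfide | c1ccccc1-n1nnnc1SC[C@@H](C)CO[Si](C)(C)C(C)(C)C | intermediate
11 | (S)-PT sulfone | O=S(=O)(C[C@@H](C)CO[Si](C)(C)C(C)(C)C)c1nnnn1-c1ccccc1 | intermediate
12 | potassio sulfone (α-sulfonyl carbanion of 11, potassium salt) | [K+].O=S(=O)([CH-][C@@H](C)CO[Si](C)(C)C(C)(C)C)c1nnnn1-c1ccccc1 | intermediate
13 | triene ester, methyl (2E,6Z,8E,10R)-11-(tert-butyldimethylsilyloxy)-2,6,10-trimethylundeca-2,6,8-trienoate | COC(=O)/C(C)=C/CC/C(C)=C\C=C\[C@@H](C)CO[Si](C)(C)C(C)(C)C | intermediate
14 | 3,6-dihydro-1,2-dioxine with enoate arm (2S,3S,6R) | COC(=O)/C(C)=C/CC[C@]1(C)C=C[C@@H]([C@@H](C)CO[Si](C)(C)C(C)(C)C)OO1 | intermediate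
15 | 1,2-dioxane with enoate arm (2S,3S,6R) | COC(=O)/C(C)=C/CC[C@]1(C)CC[C@@H]([C@@H](C)CO[Si](C)(C)C(C)(C)C)OO1 | intermediate
16 | E-allylic alcohol (2S,3S,6R) | OC/C(C)=C/CC[C@]1(C)CC[C@@H]([C@@H](C)CO[Si](C)(C)C(C)(C)C)OO1 | intermediate
17 | epoxy alcohol (2S,3S,6R,9S,10S) | OC[C@]1(C)O[C@H]1CC[C@]1(C)CC[C@@H]([C@@H](C)CO[Si](C)(C)C(C)(C)C)OO1 | intermediate
18 | epoxy aldehyde (2S,3S,6R,9S,10R) | O=C[C@]1(C)O[C@H]1CC[C@]1(C)CC[C@@H]([C@@H](C)CO[Si](C)(C)C(C)(C)C)OO1 | intermediate
19 | β-cyclocitral | CC1=C(C=O)C(C)(C)CCC1 | starting material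
20 | β-cyclogeraniol | CC1=C(CO)C(C)(C)CCC1 | intermediate
21 | β-cyclogeranyltriphenylphosphonium bromide | CC1=C(C[P+](c2ccccc2)(c2ccccc2)c2ccccc2)C(C)(C)CCC1.[Br-] | intermediate
22 | cyclogeranyl ylide | CC1=C(C=P(c2ccccc2)(c2ccccc2)c2ccccc2)C(C)(C)CCC1 | intermediate
23 | Wittig diene (E/Z at C11=C12; 2S,3S,6R,9S,10S) | CC1=C(C=C[C@]2(C)O[C@H]2CC[C@]2(C)CC[C@@H]([C@@H](C)CO[Si](C)(C)C(C)(C)C)OO2)C(C)(C)CCC1 | intermediate
24 | C1 TBS ether of 25 (2S,3S,6R,9S,10S) | CC1=C(CC[C@]2(C)O[C@H]2CC[C@]2(C)CC[C@@H]([C@@H](C)CO[Si](C)(C)C(C)(C)C)OO2)C(C)(C)CCC1 | intermediate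
25 | C1 primary alcohol (2S,3S,6R,9S,10S) | CC1=C(CC[C@]2(C)O[C@H]2CC[C@]2(C)CC[C@@H]([C@@H](C)CO)OO2)C(C)(C)CCC1 | intermediate
26 | C1 aldehyde (2R,3S,6R,9S,10S) | CC1=C(CC[C@]2(C)O[C@H]2CC[C@]2(C)CC[C@@H]([C@@H](C)C=O)OO2)C(C)(C)CCC1 | intermediate
27 | CNP0204283.1 (2R,3S,6R,9S,10S) | CC1=C(CC[C@]2(C)O[C@H]2CC[C@]2(C)CC[C@@H]([C@@H](C)C(=O)O)OO2)C(C)(C)CCC1 | target

**Total step count:** 20.
**Longest linear sequence:** 14 steps (1–4 or 5–8, then 9–14 and 17–20).

**Steps most likely to fail**

**Step 10.**
- What may go wrong: the bias exerted by C2 is weak, so O2 may attack both diene faces to a similar extent and the two cis-3,6 isomers may be hard to separate. Ene hydroperoxidation at C6–CH3/C7–H2 would lower the throughput further.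
- Fallback (from 13, back at 14): the choice of ring enantiomer passes from the substrate to a catalyst.
- The photooxygenation of 13 is run without regard to the facial ratio. The mixture of 14 and the facial isomer F1 is then submitted to a kinetic resolution by chiral-amine-catalysed Kornblum–DeLaMare ring opening (cinchona-alkaloid base, CH2Cl2, rt).
- C3–H is the only proton next to a peroxide oxygen, so each isomer has a single pathway.
- The rings of 14 and F1 are mirror images. One member of the quinine/quinidine pseudo-enantiomeric catalyst pair should therefore deprotonate F1 faster and convert it into the polar Z-γ-hydroxy enone F2. Unchanged 14 is then separated from F2 by ordinary chromatography.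

**Step 18.**
- What may go wrong: C11=C12 is flanked by the quaternary C10 and by the trimethylcyclohexenyl ring, so hydrogen transfer may be slower than disproportionation of diimide. Long exposure to the sulfinic acid by-product may also ionise the allylic tertiary C10–O bond.
- Fallback (from 16, back at 24): the oxirane is introduced last.
- Alcohol 16 is oxidised (TEMPO/PhI(OAc)2) to the E-enal F3, and ylide 22 converts it into the conjugated triene F4.
- In F4, C11=C12 lies between two sp2 carbons and no epoxide is present. Diimide reduction to the 1,5-diene F5 should be easier and still selective over the tri- and tetrasubstituted alkenes.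
- A catalyst-controlled Shi epoxidation then turns the E-trisubstituted C9=C10 alkene into the 9S,10S-oxirane 24. It uses the enantiomer of the fructose-derived ketone, made from L-sorbose, with Oxone and K2CO3 buffer in MeCN–dimethoxymethane–H2O at 0 °C. The bulky dioxirane is expected to leave the shielded ring alkene alone.

**Step 12.**
- What may go wrong: reductive cleavage of the O–O bond by the aluminium hydride may compete with reduction of the conjugated ester.
- Fallback (from 13, back at 17): all hydride and titanium chemistry is moved ahead of the peroxide.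
- DIBAL-H reduces 13 to the trienol F6. Sharpless epoxidation with L-(+)-DET touches only the allylic-alcohol alkene and gives the dienyl epoxy alcohol F7.
- With the diene now the only alkene, photooxygenation as in step 10 gives the dihydrodioxine epoxy alcohol F8.
- Amine-buffered diimide reduction of the single remaining alkene in F8 gives 17. This also removes the selectivity demand of step 11.

**Further compounds**
F1 | step 10 | facial isomer of 14 (2S,3R,6S) | COC(=O)/C(C)=C/CC[C@@]1(C)C=C[C@H]([C@@H](C)CO[Si](C)(C)C(C)(C)C)OO1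
F2 | step 10 | Z-γ-hydroxy enone (C3 ketone, C6 tertiary alcohol; 2S,6S) | COC(=O)/C(C)=C/CC[C@](C)(O)/C=C\C(=O)[C@@H](C)CO[Si](C)(C)C(C)(C)C
F3 | step 18 | E-enal from 16 (2S,3S,6R) | O=C/C(C)=C/CC[C@]1(C)CC[C@@H]([C@@H](C)CO[Si](C)(C)C(C)(C)C)OO1
F4 | step 18 | conjugated triene (9E; E/Z at C11=C12) | CC1=C(C=C/C(C)=C/CC[C@]2(C)CC[C@@H]([C@@H](C)CO[Si](C)(C)C(C)(C)C)OO2)C(C)(C)CCC1
F5 | step 18 | 1,5-diene (9E) | CC1=C(CC/C(C)=C/CC[C@]2(C)CC[C@@H]([C@@H](C)CO[Si](C)(C)C(C)(C)C)OO2)C(C)(C)CCC1
F6 | step 12 | trienol (3E,5Z,9E; 2R) | OC/C(C)=C/CC/C(C)=C\C=C\[C@@H](C)CO[Si](C)(C)C(C)(C)C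
F7 | step 12 | dienyl epoxy alcohol (3E,5Z; 2R,9S,10S) | OC[C@]1(C)O[C@H]1CC/C(C)=C\C=C\[C@@H](C)CO[Si](C)(C)C(C)(C)C
F8 | step 12 | dihydrodioxine epoxy alcohol (2S,3S,6R,9S,10S) | OC[C@]1(C)O[C@H]1CC[C@]1(C)C=C[C@@H]([C@@H](C)CO[Si](C)(C)C(C)(C)C)OO1
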